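**Plan**
- Retrosynthesis: the two MOM ethers come off last; the pyran ring is then cut at C4-C3 and O1-C2 (chromene numbering), giving ring A salicylaldehyde 14 and 2-methylprop-1-enylboronic acid 15.
- This cut is possible because C4 is attached to C4a, which lies between the oxygen-bearing carbons C8a and C5: C4 can be an aldehyde carbon ortho to a phenol, and C3, C2 and both methyl groups an isobutenyl unit.
- Further back: the formyl carbon (C4a-C4), then the CH2-aryl bond of the benzyl ketone, then the C8 prenyl group, traced to an O-prenyl ether on the oxygen para to it.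
- Forward: ring A is bought as an acetophenone, the prenyl group moves from oxygen to carbon, ring B is joined at the ketone methyl, the aldehyde is added, and the pyran ring is the only ring made.
- Stereochemistry: the target has no stereocentre and its ring alkene is cis by constraint, so nothing has to be controlled.

Key step: step 9

Remark on the chemistry: intermediates 5, 6 and 16 are racemic and the exocyclic alkene of 17 may have either geometry; their SMILES carry no stereodescriptors because this information is lost on the way to achiral 19.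

Step 1
Reactants: 1 1-(2,4-dihydroxy-6-methoxyphenyl)ethanone
Product: 2 1-[2-hydroxy-6-methoxy-4-(triisopropylsilyloxy)phenyl]ethanone
Conditions: TIPSCl, imidazole, CH2Cl2, 0 °C to rt
Reagents that add atoms: chlorotriisopropylsilane (TIPSCl), CC(C)[Si](Cl)(C(C)C)C(C)C
Why: Selective silylation of a phenol: the ortho hydroxyl is locked in a hydrogen bond to the ketone and shielded by the acetyl group, so only the free, more acidic para hydroxyl should take up the bulky silyl chloride.

Step 2
Reactants: 2 1-[2-hydroxy-6-methoxy-4-(triisopropylsilyloxy)phenyl]ethanone; 3 3-methylbut-2-en-1-ol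
Product: 4 1-[2-methoxy-6-(3-methylbut-2-enyloxy)-4-(triisopropylsilyloxy)phenyl]ethanone
Conditions: PPh3, DIAD, THF, 0 °C to rt
Reagents that add atoms: none
Why: Mitsunobu etherification: with the para phenol capped, the chelated phenol is the only acidic partner and should displace the activated primary allylic oxygen of 3 without any base, which spares the silyl ether.

Step 3
Reactants: 4 1-[2-methoxy-6-(3-methylbut-2-enyloxy)-4-(triisopropylsilyloxy)phenyl]ethanone
Product: 7 1-[6-hydroxy-2-methoxy-3-(3-methylbut-2-enyl)-4-(triisopropylsilyloxy)phenyl]ethanone, via ortho-dienone 5 (not isolated), via para-dienone 6 (not isolated)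
Conditions: PhNEt2, 200 °C, sealed tube, argon
Reagents that add atoms: none
Why: Aromatic Claisen rearrangement followed by a Cope shift (para-Claisen rearrangement): the [3,3] shift to the free ortho carbon gives the crowded dienone 5, a second [3,3] shift relays the allyl unit to the para carbon (6), and enolisation there should give the linear prenyl group beside the methoxy group and free the chelated phenol.

Step 4
Reactants: 7 1-[6-hydroxy-2-methoxy-3-(3-methylbut-2-enyl)-4-(triisopropylsilyloxy)phenyl]ethanone
Product: 8 1-[2-methoxy-6-(methoxymethoxy)-3-(3-methylbut-2-enyl)-4-(triisopropylsilyloxy)phenyl]ethanone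
Conditions: NaH (1.1 equiv), MOMCl, DMF, 0 °C to rt
Reagents that add atoms: chloromethyl methyl ether (MOMCl), COCCl
Why: O-alkylation of a sodium phenoxide (MOM protection): capping the chelated hydroxyl removes the acidic proton that would otherwise quench the ketone enolate in step 6, and this acetal later keeps this oxygen out of the ring closure.

Step 5
Reactants: 9 4-bromophenol
Product: 10 1-bromo-4-(methoxymethoxy)benzene
Conditions: MOMCl, iPr2NEt, CH2Cl2, 0 °C to rt
Reagents that add atoms: chloromethyl methyl ether (MOMCl), COCCl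
Why: MOM protection of a phenol under amine base, a routine O-alkylation that hides the acidic proton of ring B and leaves the C-Br bond ready for oxidative addition.

Step 6
Reactants: 8 1-[2-methoxy-6-(methoxymethoxy)-3-(3-methylbut-2-enyl)-4-(triisopropylsilyloxy)phenyl]ethanone; 10 1-bromo-4-(methoxymethoxy)benzene
Product: 11 1-[2-methoxy-6-(methoxymethoxy)-3-(3-methylbut-2-enyl)-4-(triisopropylsilyloxy)phenyl]-2-[4-(methoxymethoxy)phenyl]ethanone
Conditions: Pd(OAc)2 (3 mol %), 2-dicyclohexylphosphino-2'-methylbiphenyl (6 mol %), K3PO4, toluene, 90 °C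
Reagents that add atoms: none
Why: Palladium-catalysed α-arylation of a ketone enolate: zerovalent palladium formed in situ inserts into the C-Br bond of 10, the enolate of the methyl ketone (the only enolisable site) binds palladium and reductive elimination forms the CH2-aryl bond, while the two ortho substituents suppress aldol self-condensation and the mild phosphate base spares the silyl ether.

Step 7
Reactants: 11 1-[2-methoxy-6-(methoxymethoxy)-3-(3-methylbut-2-enyl)-4-(triisopropylsilyloxy)phenyl]-2-[4-(methoxymethoxy)phenyl]ethanone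
Product: 12 1-[4-hydroxy-2-methoxy-6-(methoxymethoxy)-3-(3-methylbut-2-enyl)phenyl]-2-[4-(methoxymethoxy)phenyl]ethanone
Conditions: Bu4NF, AcOH, THF, 0 °C
Reagents that add atoms: none
Why: Fluoride-induced desilylation: the electron-poor aryl silyl ether should cleave quickly at 0 °C, acetic acid buffers the phenoxide so the acidic benzylic CH2 of the ketone is not enolised, and MOM ethers are inert to fluoride.

Step 8
Reactants: 12 1-[4-hydroxy-2-methoxy-6-(methoxymethoxy)-3-(3-methylbut-2-enyl)phenyl]-2-[4-(methoxymethoxy)phenyl]ethanone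
Product: 14 6-hydroxy-4-methoxy-2-(methoxymethoxy)-3-{[4-(methoxymethoxy)phenyl]acetyl}-5-(3-methylbut-2-enyl)benzaldehyde, via salicyl alcohol 13 (not isolated)
Conditions: MgCl2, Et3N, (CH2O)n, MeCN, 80 °C; then cold dilute HCl
Reagents that add atoms: paraformaldehyde (reacting as formaldehyde), C=O
Why: Magnesium-mediated ortho-formylation (Casnati-Skattebøl reaction): the magnesium phenoxide of the single free phenol delivers formaldehyde through a six-membered transition state to the only unsubstituted carbon of ring A, the salicyl alkoxide of 13 is oxidised by a second formaldehyde through hydride transfer, and ring B, having no free phenol, should stay untouched.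

Step 9
Reactants: 14 6-hydroxy-4-methoxy-2-(methoxymethoxy)-3-{[4-(methoxymethoxy)phenyl]acetyl}-5-(3-methylbut-2-enyl)benzaldehyde; 15 2-methylprop-1-enylboronic acid
Product: 18 1-[7-methoxy-5-(methoxymethoxy)-2,2-dimethyl-8-(3-methylbut-2-enyl)-2H-chromen-6-yl]-2-[4-(methoxymethoxy)phenyl]ethanone, via allylic amine 16 (not isolated), via ortho-quinone methide 17 (not isolated)
Conditions: Bn2NH (0.3 equiv), 1,4-dioxane, 90 °C
Reagents that add atoms: none
Why: Dibenzylamine condenses with the aldehyde of 14 to an iminium ion while the neighbouring phenoxide binds the boron of 15, and the resulting tetracoordinate boronate passes its isobutenyl group intramolecularly to the iminium carbon, forming the C4-C3 bond of allylic amine 16 (Petasis borono-Mannich reaction). At 90 °C 16 should expel dibenzylamine, which re-enters the cycle, to give the vinylogous ortho-quinone methide 17. The pyran ring then closes by a thermal disrotatory oxa-6π electrocyclisation of this 1-oxatriene, the quinone methide oxygen bonding to the dimethyl-substituted terminus (O1-C2 bond) with regain of aromaticity. The closest known reaction type is the secondary-amine-catalysed condensation of salicylaldehydes with alkenylboronic acids to 2H-chromenes, applied here to a β,β-dimethyl alkenyl group and an aldehyde flanked on both sides. No stereocentre is formed and the C3=C4 alkene is cis by ring constraint. The step needs closure on the oxygen next to the prenyl-bearing carbon and reaction at the aldehyde instead of the ketone: the other ortho oxygen is capped as a MOM ether, so only one phenoxide can bind boron and only one quinone methide can form, and the ketone has no free neighbouring phenol and is shielded by two ortho substituents.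

Step 10
Reactants: 18 1-[7-methoxy-5-(methoxymethoxy)-2,2-dimethyl-8-(3-methylbut-2-enyl)-2H-chromen-6-yl]-2-[4-(methoxymethoxy)phenyl]ethanone
Product: 19 1-[5-hydroxy-7-methoxy-2,2-dimethyl-8-(3-methylbut-2-enyl)-2H-chromen-6-yl]-2-(4-hydroxyphenyl)ethanone
Conditions: 3 M aq HCl, MeOH, 45 °C
Reagents that add atoms: none
Why: Acid-catalysed acetal cleavage (MOM removal): the MOM ether beside the ketone should leave first with chelation assistance and the ring B acetal should follow, while the prenyl group, now flanked only by ether oxygens, has no free phenol to cyclise onto.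

**Compound list**
1 | 1-(2,4-dihydroxy-6-methoxyphenyl)ethanone | CC(=O)c1c(O)cc(O)cc1OC | starting material
2 | 1-[2-hydroxy-6-methoxy-4-(triisopropylsilyloxy)phenyl]ethanone | CC(=O)c1c(O)cc(O[Si](C(C)C)(C(C)C)C(C)C)cc1OC | intermediate
3 | 3-methylbut-2-en-1-ol | CC(C)=CCO | starting material
4 | 1-[2-methoxy-6-(3-methylbut-2-enyloxy)-4-(triisopropylsilyloxy)phenyl]ethanone | CC(=O)c1c(OCC=C(C)C)cc(O[Si](C(C)C)(C(C)C)C(C)C)cc1OC | intermediate
5 | 2-acetyl-3-methoxy-6-(2-methylbut-3-en-2-yl)-5-(triisopropylsilyloxy)cyclohexa-2,4-dien-1-one | CC(=O)C1=C(OC)C=C(O[Si](C(C)C)(C(C)C)C(C)C)C(C(C)(C)C=C)C1=O | intermediate (not isolated)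
6 | 2-acetyl-3-methoxy-4-(3-methylbut-2-enyl)-5-(triisopropylsilyloxy)cyclohexa-2,5-dien-1-one | CC(=O)C1=C(OC)C(CC=C(C)C)C(O[Si](C(C)C)(C(C)C)C(C)C)=CC1=O | intermediate (not isolated)
7 | 1-[6-hydroxy-2-methoxy-3-(3-methylbut-2-enyl)-4-(triisopropylsilyloxy)phenyl]ethanone | CC(=O)c1c(O)cc(O[Si](C(C)C)(C(C)C)C(C)C)c(CC=C(C)C)c1OC | intermediate
8 | 1-[2-methoxy-6-(methoxymethoxy)-3-(3-methylbut-2-enyl)-4-(triisopropylsilyloxy)phenyl]ethanone | CC(=O)c1c(OCOC)cc(O[Si](C(C)C)(C(C)C)C(C)C)c(CC=C(C)C)c1OC | intermediate
9 | 4-bromophenol | Oc1ccc(Br)cc1 | starting material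
10 | 1-bromo-4-(methoxymethoxy)benzene | COCOc1ccc(Br)cc1 | intermediate
11 | 1-[2-methoxy-6-(methoxymethoxy)-3-(3-methylbut-2-enyl)-4-(triisopropylsilyloxy)phenyl]-2-[4-(methoxymethoxy)phenyl]ethanone | COCOc1ccc(CC(=O)c2c(OCOC)cc(O[Si](C(C)C)(C(C)C)C(C)C)c(CC=C(C)C)c2OC)cc1 | intermediate
12 | 1-[4-hydroxy-2-methoxy-6-(methoxymethoxy)-3-(3-methylbut-2-enyl)phenyl]-2-[4-(methoxymethoxy)phenyl]ethanone | COCOc1ccc(CC(=O)c2c(OCOC)cc(O)c(CC=C(C)C)c2OC)cc1 | intermediate
13 | 1-[4-hydroxy-5-(hydroxymethyl)-2-methoxy-6-(methoxymethoxy)-3-(3-methylbut-2-enyl)phenyl]-2-[4-(methoxymethoxy)phenyl]ethanone | COCOc1ccc(CC(=O)c2c(OCOC)c(CO)c(O)c(CC=C(C)C)c2OC)cc1 | intermediate (not isolated)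
14 | 6-hydroxy-4-methoxy-2-(methoxymethoxy)-3-{[4-(methoxymethoxy)phenyl]acetyl}-5-(3-methylbut-2-enyl)benzaldehyde | COCOc1ccc(CC(=O)c2c(OCOC)c(C=O)c(O)c(CC=C(C)C)c2OC)cc1 | intermediate
15 | 2-methylprop-1-enylboronic acid | CC(C)=CB(O)O | starting material
16 | 1-[5-[1-(dibenzylamino)-3-methylbut-2-enyl]-4-hydroxy-2-methoxy-6-(methoxymethoxy)-3-(3-methylbut-2-enyl)phenyl]-2-[4-(methoxymethoxy)phenyl]ethanone | COCOc1ccc(CC(=O)c2c(OCOC)c(C(C=C(C)C)N(Cc3ccccc3)Cc3ccccc3)c(O)c(CC=C(C)C)c2OC)cc1 | intermediate (not isolated)
17 | 3-methoxy-5-(methoxymethoxy)-4-{[4-(methoxymethoxy)phenyl]acetyl}-2-(3-methylbut-2-enyl)-6-(3-methylbut-2-enylidene)cyclohexa-2,4-dien-1-one | COCOc1ccc(CC(=O)C2=C(OCOC)C(=CC=C(C)C)C(=O)C(CC=C(C)C)=C2OC)cc1 | intermediate (not isolated)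
18 | 1-[7-methoxy-5-(methoxymethoxy)-2,2-dimethyl-8-(3-methylbut-2-enyl)-2H-chromen-6-yl]-2-[4-(methoxymethoxy)phenyl]ethanone | COc1c(CC=C(C)C)c2c(c(OCOC)c1C(=O)Cc1ccc(OCOC)cc1)C=CC(C)(C)O2 | intermediate
19 | 1-[5-hydroxy-7-methoxy-2,2-dimethyl-8-(3-methylbut-2-enyl)-2H-chromen-6-yl]-2-(4-hydroxyphenyl)ethanone | COc1c(CC=C(C)C)c2c(c(O)c1C(=O)Cc1ccc(O)cc1)C=CC(C)(C)O2 | target

**Totals and risks**
Total step count: 10. Longest linear sequence: 9 steps (steps 1-4 and 6-10 from 1); step 5 is a one-step side branch.

Steps most likely to fail: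

1. Step 9. Iminium formation at an aldehyde flanked on both sides may be slow, so protodeboronation of 15 or intermolecular condensation of the benzylic ketone CH2 with the iminium ion could overtake the intramolecular alkenyl transfer; the allylic amine may also be reluctant to eliminate. The fallback sets out from phenol 12 and forms the other ring-to-side-chain bond instead. Heating 12 with 3-methylbut-2-enal and catalytic ethylenediammonium diacetate in toluene at 110 °C should alkylate the free carbon ortho to the phenol and give the benzylic allylic alcohol 1-[4-hydroxy-5-(1-hydroxy-3-methylbut-2-enyl)-2-methoxy-6-(methoxymethoxy)-3-(3-methylbut-2-enyl)phenyl]-2-[4-(methoxymethoxy)phenyl]ethanone F1 in the flask. This alcohol loses water to the same quinone methide 17 and closes to the chromene. The fallback comes back to the route at 18 and makes step 8 unnecessary.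

2. Step 8. Under triethylamine and excess formaldehyde the acidic CH2 between the ketone and ring B may be hydroxymethylated in competition with the ring, or the oxidation may stall at the benzyl alcohol stage. The fallback sets out from 12 and avoids any amine base. Heating 12 with PhB(OH)2, paraformaldehyde and catalytic propionic acid in toluene with removal of water (boron-templated ortho-hydroxymethylation) should give the benzodioxaborin 1-[7-methoxy-5-(methoxymethoxy)-8-(3-methylbut-2-enyl)-2-phenyl-4H-1,3,2-benzodioxaborin-6-yl]-2-[4-(methoxymethoxy)phenyl]ethanone F2. Exchange with propane-1,3-diol frees salicyl alcohol 13, which is isolated in this case, and MnO2 in CH2Cl2 oxidises the benzylic alcohol to the aldehyde. The fallback comes back to the route at 14.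

3. Step 10. Before the ring B acetal has left, the acid may add methanol or water across the electron-rich C3=C4 alkene or cause oligomerisation of the chromene. The fallback sets out from 14 and changes the order, so that no chromene is exposed to acid. Treating 14 with HCl in MeOH at rt should give the free aldehyde 2,6-dihydroxy-3-[(4-hydroxyphenyl)acetyl]-4-methoxy-5-(3-methylbut-2-enyl)benzaldehyde F3. This is condensed with 15 and catalytic Bn2NH in 1,4-dioxane at 90 °C through the amine 1-[3-[1-(dibenzylamino)-3-methylbut-2-enyl]-2,4-dihydroxy-6-methoxy-5-(3-methylbut-2-enyl)phenyl]-2-(4-hydroxyphenyl)ethanone F4 and the quinone methide 5-hydroxy-4-[(4-hydroxyphenyl)acetyl]-3-methoxy-2-(3-methylbut-2-enyl)-6-(3-methylbut-2-enylidene)cyclohexa-2,4-dien-1-one F5. Closure on the oxygen next to the prenyl-bearing carbon is then steered by the hydrogen bond that holds the other hydroxyl to the ketone. The fallback comes back to the route at 19.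

**Further compounds**
F1 | step 9 | 1-[4-hydroxy-5-(1-hydroxy-3-methylbut-2-enyl)-2-methoxy-6-(methoxymethoxy)-3-(3-methylbut-2-enyl)phenyl]-2-[4-(methoxymethoxy)phenyl]ethanone | COCOc1ccc(CC(=O)c2c(OCOC)c(C(O)C=C(C)C)c(O)c(CC=C(C)C)c2OC)cc1
F2 | step 8 | 1-[7-methoxy-5-(methoxymethoxy)-8-(3-methylbut-2-enyl)-2-phenyl-4H-1,3,2-benzodioxaborin-6-yl]-2-[4-(methoxymethoxy)phenyl]ethanone | COCOc1ccc(CC(=O)c2c(OCOC)c3COB(c4ccccc4)Oc3c(CC=C(C)C)c2OC)cc1
F3 | step 10 | 2,6-dihydroxy-3-[(4-hydroxyphenyl)acetyl]-4-methoxy-5-(3-methylbut-2-enyl)benzaldehyde | COc1c(CC=C(C)C)c(O)c(C=O)c(O)c1C(=O)Cc1ccc(O)cc1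
F4 | step 10 | 1-[3-[1-(dibenzylamino)-3-methylbut-2-enyl]-2,4-dihydroxy-6-methoxy-5-(3-methylbut-2-enyl)phenyl]-2-(4-hydroxyphenyl)ethanone | COc1c(CC=C(C)C)c(O)c(C(C=C(C)C)N(Cc2ccccc2)Cc2ccccc2)c(O)c1C(=O)Cc1ccc(O)cc1
F5 | step 10 | 5-hydroxy-4-[(4-hydroxyphenyl)acetyl]-3-methoxy-2-(3-methylbut-2-enyl)-6-(3-methylbut-2-enylidene)cyclohexa-2,4-dien-1-one | COC1=C(CC=C(C)C)C(=O)C(=CC=C(C)C)C(O)=C1C(=O)Cc1ccc(O)cc1
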